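## Analysis of the target

Target 17 is 1-(7-hydroxy-5-methoxy-2,2-dimethyl-2H-chromen-6-yl)-2-(4-methoxyphenyl)ethanone. It is a 2,2-dimethyl-2H-chromene whose benzene ring is substituted everywhere except C8, linked through a ketone and one CH2 group to a 4-methoxyphenyl ring. It has no stereocentre, and its only alkene is the endocyclic C3=C4, so the whole problem is one of constitution. Three oxygens in a phloroglucinol pattern end up as three different functions: the pyran oxygen O1 on C8a, a methyl ether on C5 and a free hydroxyl on C7. The acyl carbon sits on C6 between the last two. The sensitive sites are the styrene-like chromene double bond (acid, hydrogenation, oxidants), the CH2 between the ketone and the anisyl ring (enolisation, C-alkylation) and the electron-rich ring carbon C8. The difficulty is to tell the three oxygens apart and to make the pyran fuse on the C5 side of the acyl group, not on the C7 side. The plan rests on the contiguous pair C5(–O)/C6(–C=O) with a further oxygen on C7. An oxygen and an acyl carbon on neighbouring ring carbons are what an aryne gives when it inserts into the C–O bond of a carboxylic acid. The C7 oxygen, placed next to the aryne bond, tells the two new bonds where to go. The hydroxyl that the insertion leaves beside the ketone is then used again, to steer the pyran ring to its own side.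

## Retrosynthetic reasoning

17 from 16. The C7 oxygen is unmasked last by cutting its O–CH2OCH3 bond. While this acetal is in place, the other oxygen next to the ketone is the only free hydroxyl and can be methylated without any question of selectivity. The forward step must remove the acetal without hydrating the chromene alkene.

16 from 15. The O–CH3 bond on C5 is cut. In 15 this oxygen is a chelated phenol and the only acidic OH, so the forward step is a plain O-methylation that must leave the benzylic ketone CH2 alone.

15 from 12. The pyran is taken apart at C4–C4a, and the ring oxygen goes back to being the oxygen of an aryl 2-methylbut-3-yn-2-yl ether. This is done here and not earlier because 12 holds a hydroxyl hydrogen-bonded to the ketone on one side of the ether and an acetal-capped oxygen on the other. The chelate fixes the ring bonds so that the sigmatropic shift goes to the carbon next to the free hydroxyl. That carbon becomes C4a, so the free hydroxyl becomes the C5 oxygen. The forward step is a thermal cascade with no reagent.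

12 from 9 and 10. This is the central cut: the bond from the ring to the carbonyl carbon and the bond from the neighbouring ring carbon to its oxygen are removed together. What is left is an aryne carrying an acetal-capped oxygen next to the strained bond and the propargylic ether further round the ring, plus the acid 10 with its carbon skeleton intact. The gain is that the ketone, its ring position and exactly one free ortho hydroxyl appear in one step from an acid that is bought. No Lewis acid is needed, and a Lewis acid would not spare the acetal or the tertiary propargylic ether. The forward step must put oxygen on the aryne carbon remote from the acetal oxygen and carbon on the near one, and the aryl anion must attack the ester carbonyl before it is protonated.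

9 from 7 and 8. The tertiary O–C bond of the propargylic ether is cut. Placing the alkyne this late keeps it out of all organolithium chemistry. The forward step alkylates a phenol that sits meta to the triflate and para to silicon, so the base cannot reach the silyl triflate pair through the phenoxide.

7 from 5. The C–O bond of that phenol is traced back to a C–H bond. In 5 the ring carries triflate, silicon and acetal oxygen on three adjacent carbons, and only one C–H has no ortho neighbour. A sterically governed C–H borylation followed by oxidation therefore places the third oxygen with no protecting-group work. This replaces the double desymmetrisation that a triphenol starting material would need.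

5 from 2 and 1. The C–Si bond and the O–S bond are cut together. The ortho-bromophenol 2 gives both in one flask by O-silylation, bromine–lithium exchange, migration of silicon from oxygen to carbon and triflation of the phenoxide. The bromine in 1 already marks the carbon between the two oxygens, so no directing group has to be installed and removed. Compound 2 comes from the symmetric diol 1 by capping one hydroxyl.

## Alternatives that were turned down

Alternative 1: The pyran ring is cut at O1–C8a, C4–C4a and O1–C2 at once. This leads to 3-methoxy-5-(methoxymethoxy)benzyne A2, released from 3-methoxy-5-(methoxymethoxy)-2-(trimethylsilyl)phenyl trifluoromethanesulfonate A1, and to 3-methylbut-2-enal A3.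
- Forward step: the aldehyde oxygen of A3 adds to the aryne carbon remote from the methoxy group, the four-membered adduct opens to an ortho-quinone methide, and oxa-6π closure gives 5-methoxy-7-(methoxymethoxy)-2,2-dimethyl-2H-chromene A4.
- For: the ring and its quaternary carbon appear in one operation. The side on which the pyran fuses is set by the polarisation of the aryne and not by a thermal rearrangement. On this point it is stronger than the chosen route.
- Against: A4 still lacks the C6 acyl group. C6 lies between OMe and OMOM, but C8 lies between OMOM and the ring oxygen and is activated just as well, so metalation has no clear preference. Any acyl donor made from 10 has acidic benzylic hydrogens that an aryllithium would remove. The enal can also react with the aryne through its C=C bond. A1 costs about as many steps as 9.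
- Comparison: the chosen route gives up the one-step pyran but fixes the position of the ketone carbon in the same step that attaches it, which is the harder of the two problems.

Alternative 2: The benzene ring itself is disconnected between the acyl-bearing carbon and one hydroxyl-bearing carbon, back to methyl 8-(4-methoxyphenyl)-3,5,7-trioxooctanoate A5.
- Forward step: under Mg(OMe)2 the C6 methylene, which lies between two ketones, attacks the ester carbonyl C1. Enolisation of the six-membered triketone gives 2-(4-methoxyphenyl)-1-(2,4,6-trihydroxyphenyl)ethanone A6.
- For: no fluoride and no transition metal are needed. The side chain is part of the chain and can only end on the ring carbon between two oxygens. In A6 the para hydroxyl differs from the two chelated ortho hydroxyls, which marks the future pyran oxygen as well as the chosen route does.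
- Against: A5 has four acidic methylene groups and must be built by repeated polyanion acylations. It can also close by aldol attack of C2 on the C7 ketone to a resorcylate, or lactonise to a pyranone. A6 is what phloroglucinol F1 and 10 give in a single Friedel–Crafts step, so making the ring from a chain gains nothing. The two ortho hydroxyls of A6 are equivalent and still have to be told apart.
- Comparison: in the chosen route all three oxygens are already different before the ketone exists.

Alternative 3: Both bonds to the carbonyl carbon are cut, giving 2-iodo-1,3,5-tris(methoxymethoxy)benzene A7, carbon monoxide A8 and 4-methoxybenzylzinc chloride A9.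
- Forward step: zerovalent palladium from Pd(PPh3)4 inserts into the C–I bond, A8 inserts into the aryl–palladium bond, A9 transmetalates and reductive elimination gives 2-(4-methoxyphenyl)-1-[2,4,6-tris(methoxymethoxy)phenyl]ethanone A10.
- For: it is convergent. The iodine marks the acylation site and A7 is symmetric, so regiochemistry cannot go wrong. As a C–C bond formation it is more predictable than an aryne insertion, and here it is the stronger option.
- Against: the iodide is flanked by two ortho alkoxy groups on an electron-rich ring. Oxidative addition and CO insertion are both slowed, so direct coupling to the diarylmethane and homocoupling of A9 gain ground. A10 carries three identical acetals, so the whole task of making one oxygen the pyran oxygen, one a methyl ether and one a free hydroxyl remains, with extra protecting-group steps.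
- Comparison: the chosen insertion forms the ketone and in the same step reveals exactly one hydroxyl beside it, the one needed to direct the pyran.

Key step: step 5

Remark: the target has no stereogenic element, so only one transient diene below carries a stereodescriptor. Compounds 1, 8 and 10 are taken as purchased.

## Route

Step 1
Reactants: 1 2-bromobenzene-1,3-diol
Product: 2 2-bromo-3-(methoxymethoxy)phenol
Conditions: MOMCl (1.0 equiv), iPr2NEt, CH2Cl2, 0 °C to rt
Reagents that add atoms: chloromethyl methyl ether, COCCl
Why: Williamson-type O-alkylation of a symmetric diol with one equivalent of electrophile. The outcome is statistical, but diol, mono-ether and bis-ether differ widely in polarity, and recovered diol and bis-ether (after acid hydrolysis) can be recycled.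

Step 2
Reactants: 2 2-bromo-3-(methoxymethoxy)phenol
Product: 5 3-(methoxymethoxy)-2-(trimethylsilyl)phenyl trifluoromethanesulfonate, via aryl trimethylsilyl ether 3 (not isolated), via lithium 2-silylphenoxide 4 (not isolated)
Conditions: (Me3Si)2NH, THF, 70 °C, then evaporation; n-BuLi, THF, −78 °C; Tf2O, −78 °C
Reagents that add atoms: hexamethyldisilazane, C[Si](C)(C)N[Si](C)(C)C; trifluoromethanesulfonic anhydride, O=S(=O)(OS(=O)(=O)C(F)(F)F)C(F)(F)F
Why: O-silylation, bromine–lithium exchange and anionic 1,3 shift of silicon from oxygen to carbon (retro-Brook rearrangement) place the silyl group on the carbon that carried bromine, and the lithium phenoxide is triflated in the same flask. This is the standard route from ortho-bromophenols to ortho-silylaryl triflates, and the MOM ether is inert to n-BuLi at −78 °C.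

Step 3
Reactants: 5 3-(methoxymethoxy)-2-(trimethylsilyl)phenyl trifluoromethanesulfonate
Product: 7 5-hydroxy-3-(methoxymethoxy)-2-(trimethylsilyl)phenyl trifluoromethanesulfonate, via arylboronic pinacol ester 6 (not isolated)
Conditions: [Ir(OMe)(cod)]2 (1.5 mol%), 4,4'-di-tert-butyl-2,2'-bipyridine (3 mol%), B2pin2, THF, 60 °C; then NaBO3·4H2O, THF/H2O, rt
Reagents that add atoms: sodium perborate, [Na+].[O-]OB=O (the phenol oxygen); bis(pinacolato)diboron, CC1(C)OB(OC1(C)C)B1OC(C)(C)C(C)(C)O1 (the boryl group of 6)
Why: Iridium-catalysed aromatic C–H borylation is governed by sterics and should take the one C–H with no ortho substituent, C5, meta to both triflate and OMOM. Oxidation of the C–B bond with perborate gives the phenol at the same carbon. Borylation of ortho-silylaryl triflates is an established way to elaborate aryne precursors, and the neutral catalyst and mildly basic oxidant leave the triflate, silicon and acetal alone.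

Step 4
Reactants: 7 5-hydroxy-3-(methoxymethoxy)-2-(trimethylsilyl)phenyl trifluoromethanesulfonate; 8 3-chloro-3-methylbut-1-yne
Product: 9 3-(methoxymethoxy)-5-[(2-methylbut-3-yn-2-yl)oxy]-2-(trimethylsilyl)phenyl trifluoromethanesulfonate
Conditions: CuCl2·2H2O (1 mol%), DBU, MeCN, 0 °C
Reagents that add atoms: none
Why: Copper-catalysed O-alkylation of phenols with tertiary propargylic chlorides proceeds through a copper acetylide-derived electrophile and forms hindered aryl propargyl ethers at 0 °C. The amidine base does not activate a silyl triflate, and the phenoxide is meta to the triflate and para to silicon, so it cannot trigger loss of either.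

Step 5
Reactants: 9 3-(methoxymethoxy)-5-[(2-methylbut-3-yn-2-yl)oxy]-2-(trimethylsilyl)phenyl trifluoromethanesulfonate; 10 4-methoxyphenylacetic acid
Product: 12 1-[2-hydroxy-6-(methoxymethoxy)-4-[(2-methylbut-3-yn-2-yl)oxy]phenyl]-2-(4-methoxyphenyl)ethanone, via dialkoxybenzyne 11 (not isolated)
Conditions: CsF (4 equiv), THF, 125 °C, sealed tube
Reagents that add atoms: none
Why: Fluoride attacks the silicon of 9 and triflate leaves, giving aryne 11 with its strained bond between the former C1 and C2 and the OMOM group directly on the neighbour of C2. The caesium carboxylate of 10 should add through oxygen to C1, the carbon remote from OMOM, because the σ-withdrawing acetal oxygen stabilises the aryl anion developing at C2 and distortion of the aryne makes C1 the flatter, more electrophilic end; the ether at C5 is para to C2 and too far away to reverse this. The C2 anion then attacks the adjacent ester carbonyl through a four-membered alkoxide, which opens by C–O cleavage to the ortho-acyl phenoxide. The net result is insertion of the aryne into the C–O bond of the acid, with the new C–C(=O) bond at C2 and the new C–O bond at C1; no ring closes and no stereocentre forms. The closest known reaction is the fluoride-mediated reaction of silylaryl triflates with carboxylic acids in hot THF that gives ortho-hydroxyaryl ketones, and 3-alkoxy arynes are the class known for strong distal selectivity. The step needs oxygen at C1 and not C2, and acyl transfer and not protonation of the aryl anion; the first is secured by the OMOM group, the second by the aprotic solvent, the high temperature and the near-stoichiometric amount of acid. The terminal alkyne has no propargylic hydrogen for an ene reaction and the acetal is inert to fluoride.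

Step 6
Reactants: 12 1-[2-hydroxy-6-(methoxymethoxy)-4-[(2-methylbut-3-yn-2-yl)oxy]phenyl]-2-(4-methoxyphenyl)ethanone
Product: 15 1-[5-hydroxy-7-(methoxymethoxy)-2,2-dimethyl-2H-chromen-6-yl]-2-(4-methoxyphenyl)ethanone, via ortho-allenylphenol 13 (not isolated), via ortho-quinone methide 14 (not isolated)
Conditions: o-xylene, 145 °C
Reagents that add atoms: none
Why: Aryl propargyl ether Claisen rearrangement and tautomerisation give 13, a 1,5-hydrogen shift gives 14, and oxa-6π electrocyclisation closes the pyran; this is the standard thermal route to 2,2-dimethyl-2H-chromenes. In the phenyl numbering of 12, the hydrogen bond from the C2 hydroxyl to the ketone favours the bond-fixed form with C3=C4 double-bond character, so the [3,3] shift should go to C3, between the chelated hydroxyl and the ether oxygen, and the newly freed, non-chelated phenol oxygen closes the ring.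

Step 7
Reactants: 15 1-[5-hydroxy-7-(methoxymethoxy)-2,2-dimethyl-2H-chromen-6-yl]-2-(4-methoxyphenyl)ethanone
Product: 16 1-[5-methoxy-7-(methoxymethoxy)-2,2-dimethyl-2H-chromen-6-yl]-2-(4-methoxyphenyl)ethanone
Conditions: MeI, K2CO3, acetone, 56 °C
Reagents that add atoms: iodomethane, CI
Why: Williamson O-methylation of the only free hydroxyl. The phenol is far more acidic than the ketone CH2, so carbonate should form only the phenoxide, and the acetal and the chromene alkene are inert.

Step 8
Reactants: 16 1-[5-methoxy-7-(methoxymethoxy)-2,2-dimethyl-2H-chromen-6-yl]-2-(4-methoxyphenyl)ethanone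
Product: 17 1-(7-hydroxy-5-methoxy-2,2-dimethyl-2H-chromen-6-yl)-2-(4-methoxyphenyl)ethanone
Conditions: 3 M HCl, MeOH, 40 °C
Reagents that add atoms: none
Why: Acid-catalysed acetal exchange with methanol removes the MOM group, helped by the ortho carbonyl, which hydrogen-bonds the phenol as it is released. Methanol traps the formaldehyde unit as its dimethyl acetal, and dilute acid at this temperature should spare the chromene alkene and the two aryl methyl ethers.

## Compound list

1 | 2-bromobenzene-1,3-diol | Oc1cccc(O)c1Br | starting material
2 | 2-bromo-3-(methoxymethoxy)phenol | COCOc1cccc(O)c1Br | intermediate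
3 | [2-bromo-3-(methoxymethoxy)phenoxy]trimethylsilane | COCOc1cccc(O[Si](C)(C)C)c1Br | intermediate
4 | lithium 3-(methoxymethoxy)-2-(trimethylsilyl)phenolate | [Li+].[O-]c1cccc(OCOC)c1[Si](C)(C)C | intermediate
5 | 3-(methoxymethoxy)-2-(trimethylsilyl)phenyl trifluoromethanesulfonate | COCOc1cccc(OS(=O)(=O)C(F)(F)F)c1[Si](C)(C)C | intermediate
6 | 3-(methoxymethoxy)-5-(4,4,5,5-tetramethyl-1,3,2-dioxaborolan-2-yl)-2-(trimethylsilyl)phenyl trifluoromethanesulfonate | COCOc1cc(B2OC(C)(C)C(C)(C)O2)cc(OS(=O)(=O)C(F)(F)F)c1[Si](C)(C)C | intermediate
7 | 5-hydroxy-3-(methoxymethoxy)-2-(trimethylsilyl)phenyl trifluoromethanesulfonate | COCOc1cc(O)cc(OS(=O)(=O)C(F)(F)F)c1[Si](C)(C)C | intermediate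
8 | 3-chloro-3-methylbut-1-yne | CC(C)(Cl)C#C | starting material
9 | 3-(methoxymethoxy)-5-[(2-methylbut-3-yn-2-yl)oxy]-2-(trimethylsilyl)phenyl trifluoromethanesulfonate | COCOc1cc(OC(C)(C)C#C)cc(OS(=O)(=O)C(F)(F)F)c1[Si](C)(C)C | intermediate
10 | 4-methoxyphenylacetic acid | COc1ccc(CC(=O)O)cc1 | starting material
11 | 3-(methoxymethoxy)-5-[(2-methylbut-3-yn-2-yl)oxy]benzyne | COCOC1=CC(OC(C)(C)C#C)=CC#C1 | intermediate
12 | 1-[2-hydroxy-6-(methoxymethoxy)-4-[(2-methylbut-3-yn-2-yl)oxy]phenyl]-2-(4-methoxyphenyl)ethanone | COCOc1cc(OC(C)(C)C#C)cc(O)c1C(=O)Cc1ccc(OC)cc1 | intermediate
13 | 1-[2,4-dihydroxy-6-(methoxymethoxy)-3-(3-methylbuta-1,2-dien-1-yl)phenyl]-2-(4-methoxyphenyl)ethanone | COCOc1cc(O)c(C=C=C(C)C)c(O)c1C(=O)Cc1ccc(OC)cc1 | intermediate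
14 | (6Z)-5-hydroxy-3-(methoxymethoxy)-4-[(4-methoxyphenyl)acetyl]-6-(3-methylbut-2-en-1-ylidene)cyclohexa-2,4-dien-1-one | COCOC1=CC(=O)/C(=C\C=C(C)C)C(O)=C1C(=O)Cc1ccc(OC)cc1 | intermediate
15 | 1-[5-hydroxy-7-(methoxymethoxy)-2,2-dimethyl-2H-chromen-6-yl]-2-(4-methoxyphenyl)ethanone | COCOc1cc2OC(C)(C)C=Cc2c(O)c1C(=O)Cc1ccc(OC)cc1 | intermediate
16 | 1-[5-methoxy-7-(methoxymethoxy)-2,2-dimethyl-2H-chromen-6-yl]-2-(4-methoxyphenyl)ethanone | COCOc1cc2OC(C)(C)C=Cc2c(OC)c1C(=O)Cc1ccc(OC)cc1 | intermediate
17 | 1-(7-hydroxy-5-methoxy-2,2-dimethyl-2H-chromen-6-yl)-2-(4-methoxyphenyl)ethanone | COc1ccc(CC(=O)c2c(O)cc3c(c2OC)C=CC(C)(C)O3)cc1 | target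

## Step count and least certain steps

Total step count: 8. Longest linear sequence: 8 steps (1 to 17); 8 and 10 enter as purchased reagents.

Step 5 (key step). The most likely failure is that the aryl anion formed after carboxylate addition is protonated before it reaches the ester carbonyl. The proton can come from free acid or bifluoride, or from the acidic benzylic CH2 of the arylacetate through a six-membered transition state. The result would be plain O-arylation instead of insertion. A second danger is that the propargylic ether of 9 begins its sigmatropic shift at 125 °C before fluoride has consumed the silyl triflate, which would lead to an isomeric aryne.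

Fallback: set out from 10 and make the ketone by classical acylation. Heating 10 with phloroglucinol F1 in BF3·OEt2 at 80 °C should give 2-(4-methoxyphenyl)-1-(2,4,6-trihydroxyphenyl)ethanone F2, which is the same ketone as A6. Its para hydroxyl is the only one not hydrogen-bonded to the ketone and the most acidic, so alkylation with one equivalent of 8 (CuCl2·2H2O, DBU, MeCN, 0 °C) should give 1-{2,6-dihydroxy-4-[(2-methylbut-3-yn-2-yl)oxy]phenyl}-2-(4-methoxyphenyl)ethanone F3. One equivalent of MOMCl with iPr2NEt then caps one of the two equivalent ortho hydroxyls, while the other stays locked in the chelate. The route is rejoined at 12.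

Step 6. The [3,3] shift may go in part to the other ortho carbon, next to OMOM, if the bias from the chelated hydroxyl is too weak at 145 °C. The pyran may also close through the chelated oxygen instead of the free one. Either process gives an isomeric chromene that cannot be corrected later.

Fallback: set out from 12 and build the ring in separate, cooler steps. Semi-hydrogenation of the alkyne (H2, Pd/CaCO3 poisoned with Pb(OAc)2, quinoline) should give 1-[2-hydroxy-6-(methoxymethoxy)-4-[(2-methylbut-3-en-2-yl)oxy]phenyl]-2-(4-methoxyphenyl)ethanone F4. Its aromatic Claisen rearrangement runs near 110 °C, where the chelation bias should be larger, and gives the ortho-prenyl phenol 1-[2,4-dihydroxy-6-(methoxymethoxy)-3-(3-methylbut-2-en-1-yl)phenyl]-2-(4-methoxyphenyl)ethanone F5, which can be freed of any isomer. Dehydrogenative cyclisation of F5 with DDQ in toluene, a known way from ortho-prenyl phenols to 2,2-dimethylchromenes, returns to the route at 15.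

Step 3. The borylation may stall if the catalyst is inhibited by the crowded, heteroatom-rich substrate. The silyl triflate may also lose triflate or silicon during the aqueous oxidation.

Fallback: set out from 8 and carry the third oxygen from the start.
- Copper-catalysed alkylation of excess phloroglucinol F1 with 8 should give 5-[(2-methylbut-3-yn-2-yl)oxy]benzene-1,3-diol F6.
- Statistical capping of one hydroxyl with MOMCl gives 3-(methoxymethoxy)-5-[(2-methylbut-3-yn-2-yl)oxy]phenol F7.
- Isopropyl isocyanate with a little Et3N gives 3-(methoxymethoxy)-5-[(2-methylbut-3-yn-2-yl)oxy]phenyl N-isopropylcarbamate F8.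
- In situ N-silylation (Me3SiOTf, TMEDA), excess n-BuLi at −78 °C and Me3SiCl should lithiate between the carbamate and OMOM, since the bulky tertiary ether is a poor director. The acetylide is silylated as well, giving 3-(methoxymethoxy)-5-{[2-methyl-4-(trimethylsilyl)but-3-yn-2-yl]oxy}-2-(trimethylsilyl)phenyl N-isopropylcarbamate F9.
- K2CO3 in MeOH cleaves the alkynyl C–Si bond and, through the isocyanate, the N–H carbamate, giving 3-(methoxymethoxy)-5-[(2-methylbut-3-yn-2-yl)oxy]-2-(trimethylsilyl)phenol F10.
- Triflation with PhNTf2 and Et3N rejoins the route at 9.

Step 1. Capping one hydroxyl of a symmetric diol is statistical. Over-alkylation to the bis-ether and unreacted diol limit throughput, although not purity.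

Fallback: set out from 1 and let the silyl migration break the symmetry. Hexamethyldisilazane gives 2-bromo-1,3-bis(trimethylsilyloxy)benzene F11. Bromine–lithium exchange with n-BuLi at −78 °C creates a single carbanion, so only one silyl group can move from oxygen to carbon. Tf2O traps the resulting phenoxide, and aqueous work-up removes the remaining O-silyl group to give 3-hydroxy-2-(trimethylsilyl)phenyl trifluoromethanesulfonate F12. MOMCl with iPr2NEt at 0 °C rejoins the route at 5; only a weak amine base is used because the phenoxide of F12 can expel triflate under stronger base.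

## Further compounds

F1 | step 5 | phloroglucinol (benzene-1,3,5-triol) | Oc1cc(O)cc(O)c1
F2 | step 5 | 2-(4-methoxyphenyl)-1-(2,4,6-trihydroxyphenyl)ethanone | COc1ccc(CC(=O)c2c(O)cc(O)cc2O)cc1
F3 | step 5 | 1-{2,6-dihydroxy-4-[(2-methylbut-3-yn-2-yl)oxy]phenyl}-2-(4-methoxyphenyl)ethanone | COc1ccc(CC(=O)c2c(O)cc(OC(C)(C)C#C)cc2O)cc1
F4 | step 6 | 1-[2-hydroxy-6-(methoxymethoxy)-4-[(2-methylbut-3-en-2-yl)oxy]phenyl]-2-(4-methoxyphenyl)ethanone | COCOc1cc(OC(C)(C)C=C)cc(O)c1C(=O)Cc1ccc(OC)cc1
F5 | step 6 | 1-[2,4-dihydroxy-6-(methoxymethoxy)-3-(3-methylbut-2-en-1-yl)phenyl]-2-(4-methoxyphenyl)ethanone | COCOc1cc(O)c(CC=C(C)C)c(O)c1C(=O)Cc1ccc(OC)cc1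
F6 | step 3 | 5-[(2-methylbut-3-yn-2-yl)oxy]benzene-1,3-diol | Oc1cc(O)cc(OC(C)(C)C#C)c1
F7 | step 3 | 3-(methoxymethoxy)-5-[(2-methylbut-3-yn-2-yl)oxy]phenol | COCOc1cc(O)cc(OC(C)(C)C#C)c1
F8 | step 3 | 3-(methoxymethoxy)-5-[(2-methylbut-3-yn-2-yl)oxy]phenyl N-isopropylcarbamate | COCOc1cc(OC(C)(C)C#C)cc(OC(=O)NC(C)C)c1
F9 | step 3 | 3-(methoxymethoxy)-5-{[2-methyl-4-(trimethylsilyl)but-3-yn-2-yl]oxy}-2-(trimethylsilyl)phenyl N-isopropylcarbamate | COCOc1cc(OC(C)(C)C#C[Si](C)(C)C)cc(OC(=O)NC(C)C)c1[Si](C)(C)C
F10 | step 3 | 3-(methoxymethoxy)-5-[(2-methylbut-3-yn-2-yl)oxy]-2-(trimethylsilyl)phenol | COCOc1cc(OC(C)(C)C#C)cc(O)c1[Si](C)(C)C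
F11 | step 1 | 2-bromo-1,3-bis(trimethylsilyloxy)benzene | C[Si](C)(C)Oc1cccc(O[Si](C)(C)C)c1Br
F12 | step 1 | 3-hydroxy-2-(trimethylsilyl)phenyl trifluoromethanesulfonate | Oc1cccc(OS(=O)(=O)C(F)(F)F)c1[Si](C)(C)C
A1 | alternative 1 | 3-methoxy-5-(methoxymethoxy)-2-(trimethylsilyl)phenyl trifluoromethanesulfonate | COCOc1cc(OC)c([Si](C)(C)C)c(OS(=O)(=O)C(F)(F)F)c1
A2 | alternative 1 | 3-methoxy-5-(methoxymethoxy)benzyne | COC1=CC(OCOC)=CC#C1
A3 | alternative 1 | 3-methylbut-2-enal | CC(C)=CC=O
A4 | alternative 1 | 5-methoxy-7-(methoxymethoxy)-2,2-dimethyl-2H-chromene | COCOc1cc(OC)c2C=CC(C)(C)Oc2c1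
A5 | alternative 2 | methyl 8-(4-methoxyphenyl)-3,5,7-trioxooctanoate | COC(=O)CC(=O)CC(=O)CC(=O)Cc1ccc(OC)cc1
A6 | alternative 2 | 2-(4-methoxyphenyl)-1-(2,4,6-trihydroxyphenyl)ethanone | COc1ccc(CC(=O)c2c(O)cc(O)cc2O)cc1
A7 | alternative 3 | 2-iodo-1,3,5-tris(methoxymethoxy)benzene | COCOc1cc(OCOC)c(I)c(OCOC)c1
A8 | alternative 3 | carbon monoxide | [C-]#[O+]
A9 | alternative 3 | 4-methoxybenzylzinc chloride | COc1ccc(C[Zn]Cl)cc1
A10 | alternative 3 | 2-(4-methoxyphenyl)-1-[2,4,6-tris(methoxymethoxy)phenyl]ethanone | COCOc1cc(OCOC)c(C(=O)Cc2ccc(OC)cc2)c(OCOC)c1
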